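**Strategy.** The lactone C3–C4 bond sits between the carbonyl C2 and the oxygen-bearing C5, so the core is a reduced 2,3-dibenzylsuccinate, a 1,4-dicarbonyl. That bond is formed by oxidative cross-coupling of two lithium enolates: an (R)-oxazolidinone imide carrying the open 1,2-diarylpropane-1,3-diol half and a methyl ester carrying the trans-2-aryl-3-(hydroxymethyl)dihydrobenzofuran half. One operation joins both fully built halves and sets lactone C4; C3 is settled afterwards by equilibration to the trans lactone. Both halves come from a single anti-aldol diol, because they share the S-configured CH(CH2OH) carbon and differ only in whether the ortho phenol has closed onto the benzylic carbon.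

Key step: step 15

Remark: the MgCl2-catalysed aldol is assumed to follow the facial sense of alkylation of the chelated Z-enolate (attack opposite the 4-benzyl group); if the (S)-auxiliary gave the mirror-image anti adduct, auxiliary 17 would be used in place of 8 in step 6.

Step 1
Reactants: 1 methyl 3-(4-hydroxy-3-methoxyphenyl)propanoate; 2 allyl bromide
Product: 3 methyl 3-[3-methoxy-4-(prop-2-en-1-yloxy)phenyl]propanoate
Conditions: K2CO3, acetone, reflux
Reagents that add atoms: none
Why: Williamson etherification of the phenoxide with a reactive allylic bromide; the methyl ester is inert to carbonate in acetone.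

Step 2
Reactants: 3 methyl 3-[3-methoxy-4-(prop-2-en-1-yloxy)phenyl]propanoate
Product: 4 methyl 3-[4-hydroxy-3-methoxy-5-(prop-2-en-1-yl)phenyl]propanoate
Conditions: N,N-diethylaniline, 190 °C
Reagents that add atoms: none
Why: Aromatic Claisen rearrangement ([3,3] shift, then tautomerisation) should deliver the allyl group to the only free ortho position, the other being blocked by the methoxy group.

Step 3
Reactants: 4 methyl 3-[4-hydroxy-3-methoxy-5-(prop-2-en-1-yl)phenyl]propanoate
Product: 5 methyl 3-[4-(benzyloxy)-3-methoxy-5-(prop-2-en-1-yl)phenyl]propanoate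
Conditions: BnBr, K2CO3, DMF, 50 °C
Reagents that add atoms: benzyl bromide BrCc1ccccc1
Why: Williamson benzylation of the hindered phenol gives a protecting group that tolerates every later base, hydride and fluoride step.

Step 4
Reactants: 5 methyl 3-[4-(benzyloxy)-3-methoxy-5-(prop-2-en-1-yl)phenyl]propanoate
Product: 6 methyl 3-[4-(benzyloxy)-3-methoxy-5-(2-oxoethyl)phenyl]propanoate
Conditions: OsO4 (cat.), NaIO4, 2,6-lutidine, dioxane–H2O, rt
Reagents that add atoms: sodium periodate [Na+].[O-]I(=O)(=O)=O
Why: Lemieux–Johnson cleavage (catalytic dihydroxylation of the terminal alkene, then periodate scission) should give the arylacetaldehyde, which is used crude because it enolises and air-oxidises easily.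

Step 5
Reactants: 6 methyl 3-[4-(benzyloxy)-3-methoxy-5-(2-oxoethyl)phenyl]propanoate
Product: 7 2-[2-(benzyloxy)-3-methoxy-5-(3-methoxy-3-oxopropyl)phenyl]acetic acid
Conditions: NaClO2, NaH2PO4, 2-methyl-2-butene, t-BuOH–H2O, 0 °C → rt
Reagents that add atoms: sodium chlorite [Na+].[O-]Cl=O
Why: Pinnick oxidation converts the aldehyde into the acid without touching the ester or benzyl ether, and the alkene scavenger removes hypochlorous acid before it can chlorinate the electron-rich ring.

Step 6
Reactants: 7 2-[2-(benzyloxy)-3-methoxy-5-(3-methoxy-3-oxopropyl)phenyl]acetic acid; 8 (S)-4-benzyl-oxazolidin-2-one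
Product: 10 (S)-4-benzyl-3-{2-[2-(benzyloxy)-3-methoxy-5-(3-methoxy-3-oxopropyl)phenyl]acetyl}oxazolidin-2-one, via pivalic mixed anhydride 9 (not isolated)
Conditions: PivCl, Et3N, THF, −20 °C; then 8, LiCl, rt
Reagents that add atoms: none
Why: N-acylation through the mixed anhydride, in which the LiCl-activated oxazolidinone attacks the unhindered arylacetyl carbonyl and not the pivaloyl carbonyl; the methyl ester is not activated and stays.

Step 7
Reactants: 10 (S)-4-benzyl-3-{2-[2-(benzyloxy)-3-methoxy-5-(3-methoxy-3-oxopropyl)phenyl]acetyl}oxazolidin-2-one; 11 4-(benzyloxy)-3-methoxybenzaldehyde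
Product: 13 (S)-4-benzyl-3-{(2R,3S)-2-[2-(benzyloxy)-3-methoxy-5-(3-methoxy-3-oxopropyl)phenyl]-3-[4-(benzyloxy)-3-methoxyphenyl]-3-hydroxypropanoyl}oxazolidin-2-one, via trimethylsilyl-protected aldol adduct 12 (not isolated)
Conditions: MgCl2 (cat.), Et3N, Me3SiCl, EtOAc, rt; then 1 M HCl–THF, 0 °C
Reagents that add atoms: none
Why: Direct MgCl2-catalysed anti-aldol under soft enolisation, in which only the arylacetyl imide (not the methyl ester) enolises, the magnesium-chelated Z-enolate is attacked on the face away from the auxiliary benzyl group to set the aryl-bearing carbon, the boat-like transition state places the new hydroxyl anti to it, and silyl trapping of the aldolate prevents retro-aldol.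

Step 8
Reactants: 13 anti-aldol adduct
Product: 14 methyl 3-{4-(benzyloxy)-3-[(1S,2S)-1-[4-(benzyloxy)-3-methoxyphenyl]-1,3-dihydroxypropan-2-yl]-5-methoxyphenyl}propanoate
Conditions: NaBH4, THF–H2O, 0 °C → rt
Reagents that add atoms: none
Why: Borohydride reduces the activated exocyclic imide carbonyl to the primary alcohol and releases the auxiliary, while the unactivated methyl ester survives and neither stereocentre is touched.

Step 9
Reactants: 14 anti-diol methyl ester
Product: 15 methyl 3-{4-(benzyloxy)-3-[(1S,2S)-1-[4-(benzyloxy)-3-methoxyphenyl]-1,3-bis(tert-butyldimethylsilyloxy)propan-2-yl]-5-methoxyphenyl}propanoate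
Conditions: t-BuMe2SiOTf, 2,6-lutidine, CH2Cl2, −78 → 0 °C
Reagents that add atoms: tert-butyldimethylsilyl triflate CC(C)(C)[Si](C)(C)OS(=O)(=O)C(F)(F)F
Why: The silyl triflate with a hindered base silylates both the primary and the hindered benzylic hydroxyl, and the buffered medium avoids ionisation of the electron-rich benzylic carbon.

Step 10
Reactants: 15 bis-silyl ether methyl ester
Product: 16 3-{4-(benzyloxy)-3-[(1S,2S)-1-[4-(benzyloxy)-3-methoxyphenyl]-1,3-bis(tert-butyldimethylsilyloxy)propan-2-yl]-5-methoxyphenyl}propanoic acid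
Conditions: LiOH·H2O, THF–MeOH–H2O, rt; then 1 M HCl to pH 4, 0 °C
Reagents that add atoms: lithium hydroxide [Li+].[OH-]
Why: Saponification of the unhindered methyl ester; alkyl silyl ethers and benzyl ethers are stable to hydroxide, and the cold, brief acidification spares the benzylic silyl ether.

Step 11
Reactants: 16 bis-silyl ether acid; 17 (R)-4-benzyl-oxazolidin-2-one
Product: 19 (R)-4-benzyl-3-[3-(4-benzyloxy-3-{(1S,2S)-1-[4-(benzyloxy)-3-methoxyphenyl]-1,3-bis(tert-butyldimethylsilyloxy)propan-2-yl}-5-methoxyphenyl)propanoyl]oxazolidin-2-one (fragment 1), via pivalic mixed anhydride 18 (not isolated)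
Conditions: PivCl, Et3N, THF, −20 °C; then 17, LiCl, rt
Reagents that add atoms: none
Why: The same mixed-anhydride N-acylation as in step 6, now installing the auxiliary whose benzyl group will steer the coupling at the alpha carbon.

Step 12
Reactants: 14 anti-diol methyl ester
Product: 20 methyl 3-{3-[(1S,2S)-1,3-dihydroxy-1-(4-hydroxy-3-methoxyphenyl)propan-2-yl]-4-hydroxy-5-methoxyphenyl}propanoate
Conditions: H2 (1 atm), 10% Pd/C, EtOAc–MeOH, rt, short contact
Reagents that add atoms: none
Why: Neutral hydrogenolysis cleaves both aryl benzyl ethers quickly, and stopping at full debenzylation in the absence of acid should leave the benzylic C–OH bond intact.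

Step 13
Reactants: 20 tetraol methyl ester
Product: 21 methyl 3-[(2R,3S)-2-(4-hydroxy-3-methoxyphenyl)-3-(hydroxymethyl)-7-methoxy-2,3-dihydro-1-benzofuran-5-yl]propanoate
Conditions: TsOH·H2O (cat.), CH2Cl2–THF, 0 °C → rt, dilute
Reagents that add atoms: none
Why: Acid ionises the p-hydroxybenzylic alcohol to a stabilised benzylic cation that the ortho phenol oxygen captures in a 5-exo ring closure; the retained S carbon places the aryl group trans to CH2OH, so the carbinol carbon ends as R whatever its configuration before ionisation.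

Step 14
Reactants: 21 trans-dihydrobenzofuran phenol alcohol
Product: 22 methyl 3-[(2R,3S)-7-methoxy-2-{3-methoxy-4-[tri(propan-2-yl)silyloxy]phenyl}-3-{[tri(propan-2-yl)silyloxy]methyl}-2,3-dihydro-1-benzofuran-5-yl]propanoate (fragment 2)
Conditions: i-Pr3SiCl, imidazole, DMF, rt
Reagents that add atoms: chlorotri(propan-2-yl)silane CC(C)[Si](Cl)(C(C)C)C(C)C
Why: Imidazole-promoted silylation caps the phenol and the primary alcohol in one operation, and the bulky aryl silyl ether is chosen because it resists the amide base, aqueous borohydride and amidine base of the next three steps better than a smaller silyl group.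

Step 15
Reactants: 19 fragment 1 imide; 22 fragment 2 methyl ester
Product: 25 coupled 2,3-bis(arylmethyl)succinate imide methyl ester (S at the imide-bearing carbon; both epimers at the ester-bearing carbon), via imide lithium Z-enolate 23 (not isolated), via ester lithium enolate 24 (not isolated)
Conditions: LiN(i-Pr)2, THF, −78 °C; then Fe(acac)3, −78 °C → rt
Reagents that add atoms: none
Why: LiN(i-Pr)2 converts 19 into its chelated Z-enolate 23 and 22 into its ester enolate 24; one-electron oxidation by Fe(acac)3 (trivalent iron) within a mixed enolate aggregate gives an iron-bound alpha-carbonyl radical that is captured by the second enolate, and a second one-electron oxidation delivers the 1,4-dicarbonyl, the iron ending as divalent. The closest known reaction type is the intermolecular oxidative heterocoupling of an N-acyl oxazolidinone enolate with an ester enolate, used to assemble 2,3-dibenzylsuccinates for dibenzylbutyrolactone lignans. No ring is closed in this step: the dihydrobenzofuran is already in place and the lactone follows in step 16. The new stereocentre at the imide-bearing carbon (later lactone C4) is controlled by the benzyl group of the (R)-auxiliary, which shields one face of the chelated Z-enolate as in its alkylations and should give the S configuration; the ester-bearing carbon (later C3) is not controlled and is corrected in step 17. The step needs cross- over homo-coupling, which the unlike enolate classes (imide against ester, differing in aggregation and ease of oxidation) and a moderate excess of the recoverable ester 22 should secure, and face selectivity at one carbon only, which the auxiliary supplies. All other functionality in both fragments is aryl, benzyl and silyl ether, inert to the amide base at −78 °C and to a mild one-electron oxidant.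

Step 16
Reactants: 25 coupled succinate imide methyl ester
Product: 27 protected 3,4-bis(arylmethyl)butyrolactone (4S; both epimers at C3), via hydroxy methyl ester 26 (not isolated)
Conditions: NaBH4, THF–H2O, 0 °C → rt
Reagents that add atoms: none
Why: Borohydride reduces the imide carbonyl in preference to the hindered methyl ester, and the liberated primary alcohol closes onto that ester by 5-exo-trig acyl substitution; C4 is not enolisable and keeps its configuration.

Step 17
Reactants: 27 lactone as C3-epimer pair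
Product: 28 protected (3S,4S)-trans-3,4-bis(arylmethyl)butyrolactone
Conditions: DBU, toluene, rt → 50 °C
Reagents that add atoms: none
Why: Base-mediated equilibration through the lactone enolate at C3, the only acidic stereocentre, should converge on the thermodynamically preferred trans-3,4-disubstituted lactone and also closes any hydroxy ester left from step 16.

Step 18
Reactants: 28 protected trans lactone
Product: 29 (3S,4S)-lactone with all four hydroxyl groups free and the two phenols of the open half still benzylated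
Conditions: Bu4NF, AcOH, THF, rt → 40 °C
Reagents that add atoms: none
Why: Fluoride removes the two tert-butyldimethylsilyl and two tri(propan-2-yl)silyl groups, and the acetic acid buffer keeps the medium from becoming basic enough to open the dihydrobenzofuran through its phenoxide or to disturb the lactone.

Step 19
Reactants: 29 dibenzyl ether of the target
Product: 30 target CNP0199264.1
Conditions: H2 (1 atm), 10% Pd/C, EtOAc–MeOH, rt, short contact
Reagents that add atoms: none
Why: Neutral hydrogenolysis of the two aryl benzyl ethers ends the synthesis without acid, so the free ortho phenol of the open half cannot cyclise onto its benzylic carbinol and no stereocentre is exposed to ionising conditions.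

**Compound list**

1 | methyl 3-(4-hydroxy-3-methoxyphenyl)propanoate | COC(=O)CCc1ccc(O)c(OC)c1 | starting material
2 | allyl bromide | C=CCBr | starting material
3 | methyl 3-[3-methoxy-4-(prop-2-en-1-yloxy)phenyl]propanoate | COC(=O)CCc1ccc(OCC=C)c(OC)c1 | intermediate
4 | methyl 3-[4-hydroxy-3-methoxy-5-(prop-2-en-1-yl)phenyl]propanoate | COC(=O)CCc1cc(CC=C)c(O)c(OC)c1 | intermediate
5 | methyl 3-[4-(benzyloxy)-3-methoxy-5-(prop-2-en-1-yl)phenyl]propanoate | COC(=O)CCc1cc(CC=C)c(OCc2ccccc2)c(OC)c1 | intermediate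
6 | methyl 3-[4-(benzyloxy)-3-methoxy-5-(2-oxoethyl)phenyl]propanoate | COC(=O)CCc1cc(CC=O)c(OCc2ccccc2)c(OC)c1 | intermediate
7 | 2-[2-(benzyloxy)-3-methoxy-5-(3-methoxy-3-oxopropyl)phenyl]acetic acid | COC(=O)CCc1cc(CC(=O)O)c(OCc2ccccc2)c(OC)c1 | intermediate
8 | (S)-4-benzyl-oxazolidin-2-one | O=C1OC[C@H](Cc2ccccc2)N1 | starting material
9 | pivalic mixed anhydride of acid 7 | COC(=O)CCc1cc(CC(=O)OC(=O)C(C)(C)C)c(OCc2ccccc2)c(OC)c1 | intermediate
10 | (S)-4-benzyl-3-{2-[2-(benzyloxy)-3-methoxy-5-(3-methoxy-3-oxopropyl)phenyl]acetyl}oxazolidin-2-one | COC(=O)CCc1cc(CC(=O)N2[C@@H](Cc3ccccc3)COC2=O)c(OCc2ccccc2)c(OC)c1 | intermediate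
11 | 4-(benzyloxy)-3-methoxybenzaldehyde | COc1cc(C=O)ccc1OCc1ccccc1 | starting material
12 | O-trimethylsilyl ether of anti-aldol adduct 13 | COC(=O)CCc1cc([C@H]([C@H](O[Si](C)(C)C)c2ccc(OCc3ccccc3)c(OC)c2)C(=O)N2[C@@H](Cc3ccccc3)COC2=O)c(OCc2ccccc2)c(OC)c1 | intermediate
13 | anti-aldol adduct, (2R,3S) in the acyl chain, (S)-auxiliary | COC(=O)CCc1cc([C@H]([C@H](O)c2ccc(OCc3ccccc3)c(OC)c2)C(=O)N2[C@@H](Cc3ccccc3)COC2=O)c(OCc2ccccc2)c(OC)c1 | intermediate
14 | methyl 3-{4-(benzyloxy)-3-[(1S,2S)-1-[4-(benzyloxy)-3-methoxyphenyl]-1,3-dihydroxypropan-2-yl]-5-methoxyphenyl}propanoate | COC(=O)CCc1cc([C@H]([C@H](O)c2ccc(OCc3ccccc3)c(OC)c2)CO)c(OCc2ccccc2)c(OC)c1 | intermediate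
15 | bis(tert-butyldimethylsilyl) ether of diol 14 | COC(=O)CCc1cc([C@H]([C@H](O[Si](C)(C)C(C)(C)C)c2ccc(OCc3ccccc3)c(OC)c2)CO[Si](C)(C)C(C)(C)C)c(OCc2ccccc2)c(OC)c1 | intermediate
16 | carboxylic acid from ester 15 | OC(=O)CCc1cc([C@H]([C@H](O[Si](C)(C)C(C)(C)C)c2ccc(OCc3ccccc3)c(OC)c2)CO[Si](C)(C)C(C)(C)C)c(OCc2ccccc2)c(OC)c1 | intermediate
17 | (R)-4-benzyl-oxazolidin-2-one | O=C1OC[C@@H](Cc2ccccc2)N1 | starting material
18 | pivalic mixed anhydride of acid 16 | CC(C)(C)C(=O)OC(=O)CCc1cc([C@H]([C@H](O[Si](C)(C)C(C)(C)C)c2ccc(OCc3ccccc3)c(OC)c2)CO[Si](C)(C)C(C)(C)C)c(OCc2ccccc2)c(OC)c1 | intermediate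
19 | fragment 1, (R)-4-benzyl-3-(3-arylpropanoyl)oxazolidin-2-one carrying the protected (1S,2S) open diol | O=C(CCc1cc([C@H]([C@H](O[Si](C)(C)C(C)(C)C)c2ccc(OCc3ccccc3)c(OC)c2)CO[Si](C)(C)C(C)(C)C)c(OCc2ccccc2)c(OC)c1)N1[C@H](Cc2ccccc2)COC1=O | intermediate
20 | methyl 3-{3-[(1S,2S)-1,3-dihydroxy-1-(4-hydroxy-3-methoxyphenyl)propan-2-yl]-4-hydroxy-5-methoxyphenyl}propanoate | COC(=O)CCc1cc([C@H]([C@H](O)c2ccc(O)c(OC)c2)CO)c(O)c(OC)c1 | intermediate
21 | methyl 3-[(2R,3S)-2-(4-hydroxy-3-methoxyphenyl)-3-(hydroxymethyl)-7-methoxy-2,3-dihydro-1-benzofuran-5-yl]propanoate | COC(=O)CCc1cc(OC)c2c(c1)[C@@H](CO)[C@H](c1ccc(O)c(OC)c1)O2 | intermediate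
22 | fragment 2, bis[tri(propan-2-yl)silyl] ether of 21 | COC(=O)CCc1cc(OC)c2c(c1)[C@@H](CO[Si](C(C)C)(C(C)C)C(C)C)[C@H](c1ccc(O[Si](C(C)C)(C(C)C)C(C)C)c(OC)c1)O2 | intermediate
23 | lithium Z-enolate of imide 19 | [Li]O/C(=C\Cc1cc([C@H]([C@H](O[Si](C)(C)C(C)(C)C)c2ccc(OCc3ccccc3)c(OC)c2)CO[Si](C)(C)C(C)(C)C)c(OCc2ccccc2)c(OC)c1)N1[C@H](Cc2ccccc2)COC1=O | intermediate
24 | lithium enolate of ester 22 (double-bond geometry left open) | [Li]OC(OC)=CCc1cc(OC)c2c(c1)[C@@H](CO[Si](C(C)C)(C(C)C)C(C)C)[C@H](c1ccc(O[Si](C(C)C)(C(C)C)C(C)C)c(OC)c1)O2 | intermediate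
25 | coupled 2,3-bis(arylmethyl)succinate, (R)-oxazolidinone imide and methyl ester, S at the imide-bearing carbon, both epimers at the ester-bearing carbon | COc1cc([C@@H](O[Si](C)(C)C(C)(C)C)[C@H](CO[Si](C)(C)C(C)(C)C)c2cc(C[C@H](C(=O)N3[C@H](Cc4ccccc4)COC3=O)C(C(=O)OC)Cc3cc(OC)c4c(c3)[C@@H](CO[Si](C(C)C)(C(C)C)C(C)C)[C@H](c3ccc(O[Si](C(C)C)(C(C)C)C(C)C)c(OC)c3)O4)cc(OC)c2OCc2ccccc2)ccc1OCc1ccccc1 | intermediate
26 | hydroxy methyl ester from reduction of 25 (S at the CH2OH-bearing carbon, both epimers at the ester-bearing carbon) | COc1cc([C@@H](O[Si](C)(C)C(C)(C)C)[C@H](CO[Si](C)(C)C(C)(C)C)c2cc(C[C@H](CO)C(C(=O)OC)Cc3cc(OC)c4c(c3)[C@@H](CO[Si](C(C)C)(C(C)C)C(C)C)[C@H](c3ccc(O[Si](C(C)C)(C(C)C)C(C)C)c(OC)c3)O4)cc(OC)c2OCc2ccccc2)ccc1OCc1ccccc1 | intermediate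
27 | protected 3,4-bis(arylmethyl)butyrolactone, 4S, both epimers at C3 | COc1cc([C@@H](O[Si](C)(C)C(C)(C)C)[C@H](CO[Si](C)(C)C(C)(C)C)c2cc(C[C@@H]3COC(=O)C3Cc3cc(OC)c4c(c3)[C@@H](CO[Si](C(C)C)(C(C)C)C(C)C)[C@H](c3ccc(O[Si](C(C)C)(C(C)C)C(C)C)c(OC)c3)O4)cc(OC)c2OCc2ccccc2)ccc1OCc1ccccc1 | intermediate
28 | protected (3S,4S)-trans-3,4-bis(arylmethyl)butyrolactone | COc1cc([C@@H](O[Si](C)(C)C(C)(C)C)[C@H](CO[Si](C)(C)C(C)(C)C)c2cc(C[C@@H]3COC(=O)[C@H]3Cc3cc(OC)c4c(c3)[C@@H](CO[Si](C(C)C)(C(C)C)C(C)C)[C@H](c3ccc(O[Si](C(C)C)(C(C)C)C(C)C)c(OC)c3)O4)cc(OC)c2OCc2ccccc2)ccc1OCc1ccccc1 | intermediate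
29 | desilylated (3S,4S)-lactone, two phenols of the open half still benzylated | COc1cc([C@@H](O)[C@H](CO)c2cc(C[C@@H]3COC(=O)[C@H]3Cc3cc(OC)c4c(c3)[C@@H](CO)[C@H](c3ccc(O)c(OC)c3)O4)cc(OC)c2OCc2ccccc2)ccc1OCc1ccccc1 | intermediate
30 | CNP0199264.1 | COc1cc([C@@H](O)[C@H](CO)c2cc(C[C@@H]3COC(=O)[C@H]3Cc3cc(OC)c4c(c3)[C@@H](CO)[C@H](c3ccc(O)c(OC)c3)O4)cc(OC)c2O)ccc1O | target

**Step count.** 19 steps in total. The longest linear sequence is 16 steps (steps 1–11 and 15–19); the branch through steps 12–14 is equally long.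

**Steps most likely to fail**

Step 15. The two enolates may homodimerise instead of cross-coupling, the methyl ester enolate may self-condense before it is oxidised, or the auxiliary may give poor facial selectivity at the imide carbon in a radical-type bond formation. Cu(2-ethylhexanoate)2 (divalent copper) is the first alternative oxidant. The fallback makes the same bond by a two-electron route, the displacement of an alpha-triflyloxy ester by a chiral imide enolate. It sets out from 22 and 19 and returns at 25. Ester 22 is hydroxylated through its potassium enolate (KN(SiMe3)2, 2-(phenylsulfonyl)-3-phenyloxaziridine, THF, −78 °C) to the alpha-hydroxy ester F1, as both epimers. F1 is converted with Tf2O and 2,6-lutidine (CH2Cl2, −78 °C) into the alpha-triflate F2. Enolate 23, made from 19 with LiN(SiMe3)2 in THF at −78 °C, should then displace the triflate with inversion on the face away from the auxiliary benzyl group and give 25. Both epimers of F2 can be used, because the ester-bearing carbon is equilibrated in step 17.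

Step 7. The aldol may give eroded anti selectivity at the carbinol carbon or stall with the electron-rich aldehyde. The fallback fixes the aryl-bearing carbon by a boron syn-aldol and corrects the carbinol carbon by reagent control. It sets out from 7 and returns at 21 (closed half) and 15 (open half).
- Acid 7 is joined to auxiliary 17 as in step 6 to give the (R)-auxiliary arylacetyl imide F3.
- Evans syn-aldol of F3 with 11 (Bu2BOTf, i-Pr2NEt, CH2Cl2, −78 → 0 °C) should give the (2R,3R) syn adduct F4, and NaBH4 as in step 8 gives the (1R,2S) syn diol F5.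
- Closed half: hydrogenolysis of F5 as in step 12 gives the syn tetraol F6, which converges on 21 under the conditions of step 13 because the carbinol carbon is ionised there.
- Open half: the primary hydroxyl of F5 is silylated (t-BuMe2SiCl, imidazole) to the mono-silyl ether F7, and Dess–Martin periodinane (NaHCO3 buffer) gives the aryl ketone F8.
- Corey–Bakshi–Shibata reduction of F8 with the methyl oxazaborolidine (its enantiomer chosen to set the S carbinol) and BH3·SMe2 should give the anti mono-silyl ether F9, and t-BuMe2SiOTf with 2,6-lutidine returns to 15.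

Step 16. Borohydride may also reduce the methyl ester or the lactone once it has formed, or it may attack the ring carbonyl of the hindered imide and open the auxiliary. The fallback separates auxiliary removal from reduction. It sets out from 25 and returns at 27. LiOH–H2O2 (THF–H2O, 0 °C) should cleave the imide exocyclically to the succinic half-ester acid F10. BH3·SMe2 (THF, 0 °C) then reduces the carboxylic acid in the presence of the methyl ester to hydroxy ester 26, which lactonises to 27 on standing or under the DBU of step 17.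

**Further compounds**

F1 | step 15 | methyl 2-hydroxy-3-[(2R,3S)-dihydrobenzofuranyl]propanoate derived from 22, both epimers at the carbinol carbon | COC(=O)C(O)Cc1cc(OC)c2c(c1)[C@@H](CO[Si](C(C)C)(C(C)C)C(C)C)[C@H](c1ccc(O[Si](C(C)C)(C(C)C)C(C)C)c(OC)c1)O2
F2 | step 15 | alpha-triflate of F1, both epimers | COC(=O)C(OS(=O)(=O)C(F)(F)F)Cc1cc(OC)c2c(c1)[C@@H](CO[Si](C(C)C)(C(C)C)C(C)C)[C@H](c1ccc(O[Si](C(C)C)(C(C)C)C(C)C)c(OC)c1)O2
F3 | step 7 | (R)-4-benzyl-3-{2-[2-(benzyloxy)-3-methoxy-5-(3-methoxy-3-oxopropyl)phenyl]acetyl}oxazolidin-2-one | COC(=O)CCc1cc(CC(=O)N2[C@H](Cc3ccccc3)COC2=O)c(OCc2ccccc2)c(OC)c1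
F4 | step 7 | syn-aldol adduct, (2R,3R) in the acyl chain, (R)-auxiliary | COC(=O)CCc1cc([C@H]([C@@H](O)c2ccc(OCc3ccccc3)c(OC)c2)C(=O)N2[C@H](Cc3ccccc3)COC2=O)c(OCc2ccccc2)c(OC)c1
F5 | step 7 | (1R,2S) syn diol, carbinol epimer of 14 | COC(=O)CCc1cc([C@H]([C@@H](O)c2ccc(OCc3ccccc3)c(OC)c2)CO)c(OCc2ccccc2)c(OC)c1
F6 | step 7 | (1R,2S) syn tetraol, carbinol epimer of 20 | COC(=O)CCc1cc([C@H]([C@@H](O)c2ccc(O)c(OC)c2)CO)c(O)c(OC)c1
F7 | step 7 | primary tert-butyldimethylsilyl ether of F5 | COC(=O)CCc1cc([C@H]([C@@H](O)c2ccc(OCc3ccccc3)c(OC)c2)CO[Si](C)(C)C(C)(C)C)c(OCc2ccccc2)c(OC)c1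
F8 | step 7 | (2S)-aryl ketone from oxidation of F7 | COC(=O)CCc1cc([C@H](C(=O)c2ccc(OCc3ccccc3)c(OC)c2)CO[Si](C)(C)C(C)(C)C)c(OCc2ccccc2)c(OC)c1
F9 | step 7 | (1S,2S) anti alcohol with primary tert-butyldimethylsilyl ether | COC(=O)CCc1cc([C@H]([C@H](O)c2ccc(OCc3ccccc3)c(OC)c2)CO[Si](C)(C)C(C)(C)C)c(OCc2ccccc2)c(OC)c1
F10 | step 16 | succinic half-ester acid from hydrolysis of imide 25 (S at the acid-bearing carbon, both epimers at the ester-bearing carbon) | COc1cc([C@@H](O[Si](C)(C)C(C)(C)C)[C@H](CO[Si](C)(C)C(C)(C)C)c2cc(C[C@H](C(=O)O)C(C(=O)OC)Cc3cc(OC)c4c(c3)[C@@H](CO[Si](C(C)C)(C(C)C)C(C)C)[C@H](c3ccc(O[Si](C(C)C)(C(C)C)C(C)C)c(OC)c3)O4)cc(OC)c2OCc2ccccc2)ccc1OCc1ccccc1
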